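(The data stem from a simulated flask with made-up constants; the scatter is artificial.)

If the three columns of a run failed to add up to the charge, I looked first at the gap.

| flask | starting material | protic impurity | temperature | remark | time |
|---|---|---|---|---|---|
| winter | 0.77 M | 0.12 M | 32 °C | run made earlier |  |
| autumn | 0.77 M | 0.46 M | 60 °C | run made earlier |  |
| dawn | 0.39 M | 0.231 M | 32 °C | run made earlier |  |
| south-east | 0.77 M | 0.231 M | 20 °C |  | 2.5 h |
| north-west | 0.77 M | 0.231 M | 45 °C |  | 2.5 h |
| west | 0.77 M | 0.231 M | 70 °C |  | 2.5 h |

- winter (time / min: starting material / %, over-reaction product / %, target / %): 8.00: 57.7, 1.6, 27.6; 15.0: 44.3, 4.7, 36.5; 40.0: 25.5, 17.4, 42.7; 90.0: 14.0, 39.6, 30.8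
- autumn (time / min: starting material / %, over-reaction product / %, target / %): 2.00: 17.9, 9.7, 23.1; 4.00: 10.4, 19.1, 16.3; 12.0: 3.4, 34.6, 3.7; 25.0: 1.9, 38.3, 0.3
- dawn (time / min: starting material / %, over-reaction product / %, target / %): 15.0: 37.2, 2.4, 15.8; 30.0: 24.8, 5.3, 17.5; 60.0: 16.0, 11.7, 15.0; 90.0: 13.4, 16.1, 12.2

(readings scatter by 0.3 percentage points)

- percent here means starting material units held: one target or over-reaction product counts as two

* which of these there is most of at the end, counted by the starting material in it, south-east (target / starting material / over-reaction product)
* which of these there is most of at the end, counted by the starting material in it, north-west (target / starting material / over-reaction product)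
* which of these there is most of at the end, counted by the starting material in it, west (target / starting material / over-reaction product)
* amount of the one of these that there is most of at the end, in percent of the starting material charged, south-east
* amount of the one of these that there is most of at the end, in percent of the starting material charged, north-west
* amount of the one of these that there is most of at the end, in percent of the starting material charged, west

By the last reading the gap in winter was 15.6%, and the ratio of protic impurity to starting material charged was 15.6%. Autumn gave 59.5% against 59.7%, and dawn gave 58.3% against 59.2%. So I took one protic impurity to remove one starting material for good, with the protic impurity as the limiting reagent of that loss. For south-east, north-west and west this gave 70.0%, my ceiling: one minus the charge of protic impurity over the charge of starting material. It is the fraction of the charge that starting material, target and over-reaction product hold together after each protic impurity charged has taken one starting material.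

The forecast named target at 35.5% for south-east, over-reaction product at 66.3% for north-west and over-reaction product at 69.5% for west. Its ground for the loss was that “each impurity irreversibly destroys one starting material”.

The flasks gave target at 34.9% in south-east, over-reaction product at 66.9% in north-west and over-reaction product at 69.7% in west.

    2 starting material → target (k = 2.00 × 10⁻⁴ /M/s, Ea = 79.0 kJ/mol)
    target → over-reaction product (k = 4.90 × 10⁻⁵ /s, Ea = 89.0 kJ/mol)
    starting material + protic impurity → quenched substrate (k = 0.00270 /M/s, Ea = 60.0 kJ/mol)
    (constants at 20 °C)

The gap was quenched substrate, 30.0% in south-east after 2.50 h, against 30.0% from the ceiling. In north-west the three counted species summed to 70.0%, which matches the ceiling.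

Then I took south-east read at 6.0 h. The charges were the same, so the ceiling stayed 70.0%, and any gain in over-reaction product had to come from the other two. The computed run held 12.0% starting material, 26.2% target and 31.9% over-reaction product, together 70.1%. Over-reaction product now stood higher than target, so the forecast's choice of target held at 2.5 h but would have been wrong at that later reading.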